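**Retrosynthetic overview**
1. Target 17 ⇐ double formylation at C-6/C-8 of chroman-5,7-diol 15.
2. 15 ⇐ hydrogenation/debenzylation of 2H-chromene 14, which fixes C-4; 14 ⇐ gold-catalysed 6-endo hydroarylation of aryl propargyl ether 13, which closes the pyran ring last.
3. 13 ⇐ (1R,4S)-camphenilone 4 + 4-methylpent-1-yne 8 (exo C–C attack fixes the spiro carbon, ketone oxygen kept) + aryne from bromide 7 (cine-etherification puts that oxygen meta to both benzyloxy groups).
4. 4 ⇐ catalytic desymmetrising pinacol rearrangement (1,2-methyl shift) of meso-diol 3 ⇐ dione 2 ⇐ (±)-norcamphor 1; the shift creates the CMe2/C=O array and the absolute configuration.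
5. Ring order: norbornane (bought in 1) → benzene ring (resorcinol 5) → pyran ring.

Assumption: the target SMILES is read as (2R,4S,1′R,4′S), i.e. ether oxygen endo and C-3 exo on the norbornane, isobutyl cis to the CMe2 carbon across the pyran ring.

**Step 1**
Reactants: 1 (±)-norcamphor
Product: 2 bicyclo[2.2.1]heptane-2,3-dione
Conditions: SeO2 (1.3 equiv), xylene, 140 °C
Reagents that add atoms: selenium dioxide, O=[Se]=O
Why: Riley oxidation of the only enolisable α-CH2 (C-3) gives the α-diketone, and because this dione is achiral (meso) the racemic nature of 1 no longer matters.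

**Step 2**
Reactants: 2 bicyclo[2.2.1]heptane-2,3-dione
Product: 3 meso-(1R,2R,3S,4S)-2,3-dimethylbicyclo[2.2.1]heptane-2,3-diol (both OH endo and both CH3 exo)
Conditions: MeMgBr (4 equiv), THF, 0 → 60 °C; aq. NH4Cl
Reagents that add atoms: methylmagnesium bromide, C[Mg]Br
Why: Double Grignard 1,2-addition to a non-enolisable dione, each carbonyl being attacked from the less hindered exo face (no 7-syn substituent), gives the cis-endo,endo-diol, and the minor trans-diol is removed by crystallisation.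

**Step 3**
Reactants: 3 meso-diol
Product: 4 (1R,4S)-3,3-dimethylbicyclo[2.2.1]heptan-2-one [(1R,4S)-camphenilone]
Conditions: IDPi [BINOL-derived imidodiphosphorimidate Brønsted acid, N-SO2CF3, 3,3′-Ar = 3,5-(CF3)2C6H3; enantiomer chosen by screening to give (1R,4S)] 3 mol%, 5 Å MS, CHCl3–cyclohexane, −20 °C
Reagents that add atoms: none
Why: Proposed new method: catalytic enantioselective desymmetrising pinacol rearrangement, in which the confined chiral acid ionises one of the two enantiotopic tertiary endo-OH groups (the 3S carbinol) inside its chiral anion pocket, the exo-CH3 on C-2 then shifts across the exo face (the preferred exo-3,2 shift of 2-norbornyl cations) and the O-protonated ketone is an irreversible sink, so the quaternary CMe2 carbon, the carbonyl and both bridgehead configurations are set in one event; the closest known reaction types are chiral phosphoric acid catalysed pinacol rearrangements of aryl-stabilised diols and IDPi-catalysed Wagner–Meerwein shifts of purely aliphatic cations.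

**Step 4**
Reactants: 5 resorcinol
Product: 7 2,4-bis(benzyloxy)-1-bromobenzene, via 1,3-bis(benzyloxy)benzene 6 (not isolated)
Conditions: BnBr (2.2 equiv), K2CO3, MeCN, 70 °C; then NBS (1.0 equiv), 0 °C
Reagents that add atoms: benzyl bromide, BrCc1ccccc1; N-bromosuccinimide, O=C1CCC(=O)N1Br
Why: Williamson O-benzylation followed in the same pot by electrophilic aromatic bromination, which goes para to one benzyloxy group and ortho to the other (C-4 of the resorcinol ring) and not to the crowded C-2.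

**Step 5**
Reactants: 4 (1R,4S)-camphenilone; 8 4-methylpent-1-yne; 7 2,4-bis(benzyloxy)-1-bromobenzene
Product: 13 (1R,2R,4S)-2-[3,5-bis(benzyloxy)phenoxy]-3,3-dimethyl-2-(4-methylpent-1-yn-1-yl)bicyclo[2.2.1]heptane, via lithium 4-methylpent-1-yn-1-ide 9 (not isolated), via lithium exo-alkynyl endo-alkoxide 10 (not isolated), via 3,5-bis(benzyloxy)benzyne 11 (not isolated), via ortho-lithiated aryl ether 12 (not isolated)
Conditions: 8 (1.3 equiv), n-BuLi (1.2 equiv), THF, −78 °C; 4, −78 → 0 °C; then 7 (2.5 equiv) and lithium 2,2,6,6-tetramethylpiperidide (2.6 equiv) added slowly, −40 → 0 °C; H2O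
Reagents that add atoms: none
Why: Acetylide 1,2-addition to the non-enolisable ketone from the exo face puts the new carbon exo and leaves the ketone oxygen endo (this sets the future spiro centre), and the alkoxide then adds to aryne 11 (elimination–addition, cine-substitution) at the aryne carbon remote from the neighbouring benzyloxy group, so the oxygen lands meta to both benzyloxy groups with retention at the carbinol carbon because its C–O bond is never broken.

**Step 6**
Reactants: 13 aryl propargyl ether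
Product: 14 (1′R,2S,4′S)-5,7-bis(benzyloxy)-3′,3′-dimethyl-4-(2-methylpropyl)spiro[chromene-2,2′-bicyclo[2.2.1]heptane]
Conditions: [Au(NCMe){P(t-Bu)2(biphenyl-2-yl)}]SbF6 (3 mol%), CH2Cl2, 23 °C
Reagents that add atoms: none
Why: Gold-catalysed 6-endo-dig intramolecular hydroarylation (Friedel–Crafts-type attack of the ring carbon ortho to the ether oxygen and ortho/para to the benzyloxy groups on the π-activated alkyne, then protodeauration) gives the 4-substituted 2H-chromene without touching the stereocentres, the two ortho positions being equivalent.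

**Step 7**
Reactants: 14 2H-chromene
Product: 15 (1′R,2R,4S,4′S)-3′,3′-dimethyl-4-(2-methylpropyl)-3,4-dihydrospiro[chromene-2,2′-bicyclo[2.2.1]heptane]-5,7-diol
Conditions: H2 (3 atm), Pd/C (10 wt%), EtOAc–EtOH, 23 °C
Reagents that add atoms: none
Why: Heterogeneous catalytic hydrogenation adds H2 syn to C3=C4 from the face opposite the CMe2 carbon (its exo-methyl lies directly over C-3, whereas the other face carries only the bridgehead C-1′–H), which puts H-4 cis to C-1′ and the isobutyl group cis to C-3′ (4S), and the benzyl ethers are removed by hydrogenolysis in the same operation.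

**Step 8**
Reactants: 15 chroman-5,7-diol
Product: 17 (1′R,2R,4S,4′S)-5,7-dihydroxy-3′,3′-dimethyl-4-(2-methylpropyl)-3,4-dihydrospiro[chromene-2,2′-bicyclo[2.2.1]heptane]-6,8-dicarbaldehyde, via bis(iminium) dichloride 16 (not isolated)
Conditions: POCl3 (4 equiv), DMF (6 equiv), MeCN, 0 → 23 °C; then H2O, 50 °C
Reagents that add atoms: N,N-dimethylformamide, CN(C)C=O; water, O
Why: Double Vilsmeier–Haack formylation at the two free ring positions (C-6 and C-8, each ortho/para to three oxygen donors) followed by hydrolysis of the bis(iminium) salt, with no strong Lewis acid present so the tertiary alkyl aryl ether and the stereocentres are untouched.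

**Compound list**
1 | (±)-norcamphor, rac-bicyclo[2.2.1]heptan-2-one | O=C1CC2CCC1C2 | starting material
2 | bicyclo[2.2.1]heptane-2,3-dione (meso) | O=C1[C@@H]2CC[C@@H](C2)C1=O | intermediate
3 | meso-(1R,2R,3S,4S)-2,3-dimethylbicyclo[2.2.1]heptane-2,3-diol (OH endo, CH3 exo) | C[C@@]1(O)[C@@H]2CC[C@@H](C2)[C@]1(C)O | intermediate
4 | (1R,4S)-3,3-dimethylbicyclo[2.2.1]heptan-2-one, (1R,4S)-camphenilone | O=C1[C@@H]2CC[C@@H](C2)C1(C)C | intermediate
5 | resorcinol, benzene-1,3-diol | Oc1cccc(O)c1 | starting material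
6 | 1,3-bis(benzyloxy)benzene | c1ccc(COc2cccc(OCc3ccccc3)c2)cc1 | intermediate
7 | 2,4-bis(benzyloxy)-1-bromobenzene | Brc1ccc(OCc2ccccc2)cc1OCc1ccccc1 | intermediate
8 | 4-methylpent-1-yne | C#CCC(C)C | starting material
9 | lithium 4-methylpent-1-yn-1-ide | [Li]C#CCC(C)C | intermediate
10 | lithium (1R,2R,4S)-3,3-dimethyl-2-(4-methylpent-1-yn-1-yl)bicyclo[2.2.1]heptan-2-olate (alkynyl exo, O endo) | CC(C)CC#C[C@@]1(O[Li])[C@@H]2CC[C@@H](C2)C1(C)C | intermediate
11 | 3,5-bis(benzyloxy)benzyne (3,5-bis(benzyloxy)-1,2-didehydrobenzene) | C1#CC(OCc2ccccc2)=CC(OCc2ccccc2)=C1 | intermediate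
12 | {2,4-bis(benzyloxy)-6-[(1R,2R,4S)-3,3-dimethyl-2-(4-methylpent-1-yn-1-yl)bicyclo[2.2.1]heptan-2-yl]oxyphenyl}lithium | CC(C)CC#C[C@@]1(Oc2cc(OCc3ccccc3)cc(OCc3ccccc3)c2[Li])[C@@H]2CC[C@@H](C2)C1(C)C | intermediate
13 | (1R,2R,4S)-2-[3,5-bis(benzyloxy)phenoxy]-3,3-dimethyl-2-(4-methylpent-1-yn-1-yl)bicyclo[2.2.1]heptane (aryloxy endo, alkynyl exo) | CC(C)CC#C[C@@]1(Oc2cc(OCc3ccccc3)cc(OCc3ccccc3)c2)[C@@H]2CC[C@@H](C2)C1(C)C | intermediate
14 | (1′R,2S,4′S)-5,7-bis(benzyloxy)-3′,3′-dimethyl-4-(2-methylpropyl)spiro[chromene-2,2′-bicyclo[2.2.1]heptane] (O-1 endo, C-3 exo) | CC(C)CC1=C[C@@]2(Oc3cc(OCc4ccccc4)cc(OCc4ccccc4)c31)[C@@H]1CC[C@@H](C1)C2(C)C | intermediate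
15 | (1′R,2R,4S,4′S)-3′,3′-dimethyl-4-(2-methylpropyl)-3,4-dihydrospiro[chromene-2,2′-bicyclo[2.2.1]heptane]-5,7-diol | CC(C)C[C@H]1C[C@@]2(Oc3cc(O)cc(O)c31)[C@@H]1CC[C@@H](C1)C2(C)C | intermediate
16 | 6,8-bis[(dimethyliminio)methyl] derivative of 15, dichloride | CC(C)C[C@H]1C[C@@]2(Oc3c(C=[N+](C)C)c(O)c(C=[N+](C)C)c(O)c31)[C@@H]1CC[C@@H](C1)C2(C)C.[Cl-].[Cl-] | intermediate
17 | (1′R,2R,4S,4′S)-5,7-dihydroxy-3′,3′-dimethyl-4-(2-methylpropyl)-3,4-dihydrospiro[chromene-2,2′-bicyclo[2.2.1]heptane]-6,8-dicarbaldehyde | CC(C)C[C@H]1C[C@@]2(Oc3c(C=O)c(O)c(C=O)c(O)c31)[C@@H]1CC[C@@H](C1)C2(C)C | target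

**Totals**
Total step count: 8. Longest linear sequence: 7 steps (1 → 2 → 3 → 5 → 6 → 7 → 8); step 4 is the one-step side branch.

**Steps most likely to fail**

Step 3 (the proposed desymmetrising pinacol shift) may give low ee or low turnover because water is released. The fallback uses known chemistry, sets out from 1 and comes back at 4, bypassing 2 and 3. NaBH4 reduction of 1 (exo hydride delivery) gives (±)-endo-bicyclo[2.2.1]heptan-2-ol F1. Lipase-catalysed acetylation with vinyl acetate (Candida rugosa lipase, kinetic resolution) is predicted by the empirical lipase rule to acylate the 2R alcohol; this leaves (1R,2S,4S)-bicyclo[2.2.1]heptan-2-ol F2 and gives (1S,2R,4R)-bicyclo[2.2.1]heptan-2-yl acetate F3, which is discarded. Swern oxidation of F2 gives (1R,4S)-bicyclo[2.2.1]heptan-2-one F4. Exhaustive α-methylation (KH, excess MeI, THF; only C-3 can enolise) then gives 4.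

Step 5 (intermolecular capture of the aryne by a very hindered tertiary alkoxide in competition with the amide base) may give low yield. The fallback sets out from 4 (using 7) and comes back at 14; it makes the C–C bond first and closes the C–O bond by an intramolecular benzyne ring closure. Aldol addition of the kinetic lithium enolate of 4-methylpentan-2-one (LDA, THF, −78 °C) to 4 gives 1-[(1R,2R,4S)-2-hydroxy-3,3-dimethylbicyclo[2.2.1]heptan-2-yl]-4-methylpentan-2-one F5. Bromine–lithium exchange on 7 (n-BuLi, −78 °C) gives [2,4-bis(benzyloxy)phenyl]lithium F6, which is added to F5 with CeCl3 to give 2-[2,4-bis(benzyloxy)phenyl]-1-[(1R,2R,4S)-2-hydroxy-3,3-dimethylbicyclo[2.2.1]heptan-2-yl]-4-methylpentan-2-ol F7. NBS brominates the aryl ring para to the 2-benzyloxy group to give 2-[2,4-bis(benzyloxy)-5-bromophenyl]-1-[(1R,2R,4S)-2-hydroxy-3,3-dimethylbicyclo[2.2.1]heptan-2-yl]-4-methylpentan-2-ol F8. Lithium 2,2,6,6-tetramethylpiperidide (3.5 equiv) removes the only hydrogen ortho to bromine, and the tethered tertiary alkoxide closes the six-membered ring on the aryne carbon next to the side chain to give (1′R,2R,4′S)-5,7-bis(benzyloxy)-3′,3′-dimethyl-4-(2-methylpropyl)-3,4-dihydrospiro[chromene-2,2′-bicyclo[2.2.1]heptan]-4-ol F9. Dehydration with Burgess reagent then gives 14.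

Step 7 (substrate-controlled facial selectivity at C-4) may be too low. The fallback sets out from 14 and comes back at 15; it uses catalyst control in place of substrate control. Homogeneous hydrogenation with [Ir(cod)(L)]B[C6H3(CF3)2]4, L = (S)-4-tert-butyl-2-[2-(diphenylphosphino)phenyl]-4,5-dihydrooxazole (or its antipode, whichever is matched with the substrate bias; H2 50 bar, CH2Cl2), gives (1′R,2R,4S,4′S)-5,7-bis(benzyloxy)-3′,3′-dimethyl-4-(2-methylpropyl)-3,4-dihydrospiro[chromene-2,2′-bicyclo[2.2.1]heptane] F10. Hydrogenolysis (H2, Pd(OH)2/C, EtOAc) then gives 15.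

**Further compounds**
F1 | step 3 | (±)-endo-bicyclo[2.2.1]heptan-2-ol (racemate, one enantiomer drawn) | O[C@@H]1[C@@H]2CC[C@@H](C2)C1
F2 | step 3 | (1R,2S,4S)-bicyclo[2.2.1]heptan-2-ol (endo) | O[C@@H]1[C@@H]2CC[C@@H](C2)C1
F3 | step 3 | (1S,2R,4R)-bicyclo[2.2.1]heptan-2-yl acetate (endo) | CC(=O)O[C@H]1[C@H]2CC[C@H](C2)C1
F4 | step 3 | (1R,4S)-bicyclo[2.2.1]heptan-2-one | O=C1[C@@H]2CC[C@@H](C2)C1
F5 | step 5 | 1-[(1R,2R,4S)-2-hydroxy-3,3-dimethylbicyclo[2.2.1]heptan-2-yl]-4-methylpentan-2-one | CC(C)CC(=O)C[C@@]1(O)[C@@H]2CC[C@@H](C2)C1(C)C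
F6 | step 5 | [2,4-bis(benzyloxy)phenyl]lithium | [Li]c1ccc(OCc2ccccc2)cc1OCc1ccccc1
F7 | step 5 | 2-[2,4-bis(benzyloxy)phenyl]-1-[(1R,2R,4S)-2-hydroxy-3,3-dimethylbicyclo[2.2.1]heptan-2-yl]-4-methylpentan-2-ol (epimers at the benzylic carbinol) | CC(C)CC(O)(C[C@@]1(O)[C@@H]2CC[C@@H](C2)C1(C)C)c1ccc(OCc2ccccc2)cc1OCc1ccccc1
F8 | step 5 | 2-[2,4-bis(benzyloxy)-5-bromophenyl]-1-[(1R,2R,4S)-2-hydroxy-3,3-dimethylbicyclo[2.2.1]heptan-2-yl]-4-methylpentan-2-ol (epimers at the benzylic carbinol) | CC(C)CC(O)(C[C@@]1(O)[C@@H]2CC[C@@H](C2)C1(C)C)c1cc(Br)c(OCc2ccccc2)cc1OCc1ccccc1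
F9 | step 5 | (1′R,2R,4′S)-5,7-bis(benzyloxy)-3′,3′-dimethyl-4-(2-methylpropyl)-3,4-dihydrospiro[chromene-2,2′-bicyclo[2.2.1]heptan]-4-ol (C-4 epimers) | CC(C)CC1(O)C[C@@]2(Oc3cc(OCc4ccccc4)cc(OCc4ccccc4)c31)[C@@H]1CC[C@@H](C1)C2(C)C
F10 | step 7 | (1′R,2R,4S,4′S)-5,7-bis(benzyloxy)-3′,3′-dimethyl-4-(2-methylpropyl)-3,4-dihydrospiro[chromene-2,2′-bicyclo[2.2.1]heptane] | CC(C)C[C@H]1C[C@@]2(Oc3cc(OCc4ccccc4)cc(OCc4ccccc4)c31)[C@@H]1CC[C@@H](C1)C2(C)C
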